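Multiplying a start rate by the time is the trap in a flask whose rate falls as it runs.

all flasks: J 0.80 M
- north-east: G 0.68 M; run made earlier
- west: G 1 M; run made earlier
- alder: G 0.800 M; time 40 h
- maple: G 1.20 M; time 40 h

| run | time / h | J / % | Q / % |
|---|---|---|---|
| north-east | 6.00 | 54.3 | 43.8 |
| north-east | 12.0 | 39.7 | 59.7 |
| north-east | 20.0 | 29.3 | 69.9 |
| north-east | 25.0 | 25.2 | 73.9 |
| north-east | 30.0 | 22.8 | 75.5 |
| north-east | 40.0 | 19.5 | 79.1 |
| west | 2.50 | 60.8 | 38.9 |
| west | 8.00 | 32.5 | 65.0 |
| west | 15.0 | 18.3 | 79.4 |
| west | 20.0 | 11.8 | 86.2 |
| west | 30.0 | 5.5 | 91.5 |
| west | 40.0 | 2.8 | 94.4 |

(readings scatter by 0.5 percentage points)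

- part of the J that has reacted at the end, alder
- part of the J that has reacted at the end, maple
- what raising the concentration of G from its lowest to its highest value here does to the part of the J that has reacted (changes below 5 percentage points count as none) (no change / it rises / it falls)

- the earlier runs were read with a standard deviation of 0.5 percentage points

In north-east, J levels towards 15.0 % of its charge, the floor that one-to-one consumption leaves when G is short, so the rate is taken as a constant times J times G. The west readings at 40.0 h give 10.4 /M for the clock, the rate constant summed over the time from the start. At 20.0 h the same reading is 4.57 /M, less than the 5.18 /M of an even clock, so it is read at the asked time.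

Reckoned on the clock's average, J leaves alder at its start at 0.207 /h of its charge. Over 40 h that promises 8.29 charges. A first pass, with J's own fraction slowing the rate and G held, leaves 0.0251 %. Going round again, G falls with J in this equimolar flask, which adds a second factor of the same fraction. The rate then goes as the fraction squared, and the reciprocal of the fraction left climbs from one by 8.29. That leaves 10.8 %, so 89.2 % has reacted, and the end rate stands a factor 86.3 below the start.

In maple, J is the limiting reagent and G's factor ends near 33.3 %. The clock times the excess gives 4.14, which leaves 0.534 %, so 99.5 % has reacted. The rise of 10 points exceeds 5 points.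

The forecast gives 89.3 % (87.5 % to 90.8 %) for alder and 99.4 % (98.8 % to 99.8 %) for maple, a shade under the maple figure above, with the verdict it rises, and calls the drift of its rate constant “unexplained but consistent”.

The flasks give 89.3 % for alder and 99.5 % for maple: it rises, by 10 points.

    J + G → E + Q (k = 0.00519 /M/min)
    E + Q → X (k = 0.00290 /M/min)
    G + E ⇌ D, settled at all times (K = 37.2 /M)
    E → Z (k = 0.0492 /min)

The difference in the charge of G is the main reason for the rise: maple, run with the G of alder, ends at 89.3 % instead of 99.5 %. Within alder, the falling level of G accounts for part of what stays unreacted: with G held, alder reaches >99.9 % instead of 89.3 %, which is where the first pass with the clock of 10.4 /M pointed. In maple the same hold gains 0.54 points, for there 33.2 % of the charged G is free at the end, against 10.4 % in alder.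

(Readings and results are simulated for substances that don't exist; noise was put on by code.)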